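4 questions stood on 3 flasks: how much electrophile had reacted after 30 min at each charge of free base, and how that part moved with the charge.

| setting | Monday's | south-east | south | east |
|---|---|---|---|---|
| electrophile | 0.020 M | 0.020 M | 0.020 M | 0.020 M |
| nucleophile | 0.040 M | 0.0400 M | 0.0400 M | 0.0400 M |
| free base | 0.057 M | 0.0220 M | 0.0290 M | 0.0370 M |
| remark | run made earlier |  |  |  |
| time |  | 30 min | 30 min | 30 min |

Monday's run (percent of the electrophile charged)

| time / min | electrophile / % | product / % |
|---|---|---|
| 5.00 | 96.2 | 4.1 |
| 10.0 | 91.8 | 8.5 |
| 15.0 | 87.6 | 12.8 |
| 20.0 | 83.4 | 16.5 |
| 25.0 | 80.5 | 19.6 |
| 30.0 | 76.8 | 23.0 |

(each reading ± 0.3 percentage points)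

- part of the electrophile that has reacted at the end, south-east
- part of the electrophile that has reacted at the end, south
- part of the electrophile that has reacted at the end, east
- what raising the concentration of free base from its lowest to its highest value here does to the part of the electrophile that has reacted (changes below 5 percentage points count as none) (it rises / no change / it falls)

- the numbers in the tables scatter by 0.3 percentage points (one standard deviation)
- no earlier run changes the charge of free base; that part of a forecast is a guess

In Monday's run at 30.0 min, 76.8 % of the electrophile was left and the product stood at 23.0 %, so the two balanced within the scatter of 0.3 percentage points. I took the step of electrophile with nucleophile as slow and the capture of the acid set free by free base as instantaneous. The rate was then proportional to electrophile times nucleophile, with free base absent from it; this was my assumption, since no earlier run changed that charge. For such a rate, the logarithm of nucleophile left over electrophile left, each as a fraction of its charge, grows linearly in time, with slope equal to the constant times the difference of the charges. Monday's last reading gave 0.234 /M/min, the second-order rate constant.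

Electrophile and nucleophile were charged as on Monday, so I drew one curve for south-east, south and east. The reacted part starts with slope 0.00938 /min and reaches 23.2 % at 30 min, where the slope, the constant times electrophile left as a fraction times nucleophile left, has eased to 0.00637 /min. Even the lowest charge of free base, 0.0220 M, exceeds the 0.020 M of electrophile, so I drew no knee. Half the electrophile has reacted by 86.5 min, and the curve runs on toward the whole charge. I therefore committed to 23.2 % in each flask and to no change.

The forecast differed from this, with 15 %, 17 % and 19 % and the trend "no change", and said of itself: “This is a guess, and the ranges are wide.”

The flasks gave 22.8 %, 22.8 % and 22.8 %, a change of 0 points, so the trend was "no change".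

    electrophile + nucleophile ⇌ acid set free + product (K = 0.320, k = 0.230 /M/min)
    acid set free + free base ⇌ salt of the base, settled at all times (K = 4.20 × 10⁶ /M)
    nucleophile + acid set free ⇌ protonated nucleophile, settled at all times (K = 300 /M)

The neighbouring flask was south with 0.016 M of nucleophile, 0.800 equiv to the electrophile, which made nucleophile the limiting reagent there. Its starting slope from 0.234 /M/min was 0.00374 /min, and the same logarithmic law, now with a negative difference of charges, gave 9.97 % reacted at 30 min. At 30.0 min the neighbouring flask held 90 % of its electrophile and 88 % of its nucleophile, and the part of the electrophile that had reacted was 9.82 %.

The earlier runs and the new flask are simulated for an exercise.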